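**Retrosynthetic overview**
- Feature: in the oxolane ring (O1, C2–C5), C4 carries a benzylic carbinol carbon and its neighbour C5 is a bare CH2 bound to O1. The bonds O1–C5, C4–C(carbinol) and C(carbinol)–aryl therefore all start from the two-carbon unit C4–C5, which can be an alkyne that takes up a hydroxyl, CO and an aryl group.
- Endgame (retro): the benzyl ethers come off last. The S carbinol comes from the aryl ketone by catalyst-controlled transfer hydrogenation, C4 from syn-hydrogenation of C4=C5 of a 4-aroyl-2,3-dihydrofuran on the face opposite the cis C2/C3 groups, and C5–H from C5–SiMe3.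
- Key disconnection: 4-aroyl-5-silyl-2,3-dihydrofuran ⇒ syn homopropargylic alcohol + CO + aryl iodide, by aroylpalladium-triggered 5-endo-dig oxypalladation followed by reductive elimination.
- Alkynol ⇒ Evans syn-aldol of an N-(3-benzyloxypropanoyl)oxazolidinone with O-benzylvanillin (sets C2 and C3), then Weinreb amide, aldehyde and Corey–Fuchs alkynylation with a Me3SiCl quench.
- Ring order: the oxolane is the only ring that is built, and it closes in the key step.

Key step: step 10

Remark on the chemistry: ring atoms are numbered O1, C2 (aryl), C3 (CH2OH), C4 (carbinol-bearing) and C5 (CH2). The SMILES reads as 2S,3S,4S with an S carbinol and all three ring substituents on one face, and the route is planned for exactly this isomer.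

**Route**

Step 1
Reactants: 1 3-(benzyloxy)propanoic acid; 2 (S)-4-benzyl-2-oxazolidinone
Product: 4 (S)-4-benzyl-3-[3-(benzyloxy)propanoyl]oxazolidin-2-one, via mixed pivalic anhydride 3 (not isolated)
Conditions: t-BuCOCl, Et3N, THF, −20 °C; then LiCl, 2, −20 °C to rt
Reagents that add atoms: pivaloyl chloride, CC(C)(C)C(=O)Cl (its acyl group stands only in 3)
Why: N-acylation of the oxazolidinone through a mixed anhydride with LiCl activation is a standard mild imide synthesis, and the nucleophile should attack the less hindered acyl carbon of 3.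

Step 2
Reactants: 4 (S)-4-benzyl-3-[3-(benzyloxy)propanoyl]oxazolidin-2-one; 5 O-benzylvanillin (4-benzyloxy-3-methoxybenzaldehyde)
Product: 8 (S)-4-benzyl-3-[(2S,3S)-2-(benzyloxymethyl)-3-(4-benzyloxy-3-methoxyphenyl)-3-hydroxypropanoyl]oxazolidin-2-one (syn-aldol), via Z-boron enolate 6 (not isolated), via boron aldolate 7 (not isolated)
Conditions: Bu2BOTf, Et3N, CH2Cl2, −78 to 0 °C; 5, −78 to 0 °C; then pH 7 buffer, MeOH, 30% H2O2, 0 °C
Reagents that add atoms: dibutylboron triflate, CCCCB(CCCC)OS(=O)(=O)C(F)(F)F (its Bu2B group stands only in 6 and 7)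
Why: Evans syn-aldol reaction, in which the Z-boron enolate reacts through a closed Zimmerman–Traxler chair on the enolate face left open by the benzyl group of the (S)-auxiliary, which should set both stereocentres (later C3 and C2 of the ring) as 2S,3S, while the covalent B–O enolate is not expected to expel benzyloxide at or below 0 °C.

Step 3
Reactants: 8 syn-aldol imide
Product: 9 (2S,3S)-2-(benzyloxymethyl)-3-(4-benzyloxy-3-methoxyphenyl)-3-hydroxy-N-methoxy-N-methylpropanamide
Conditions: MeONHMe·HCl, AlMe3, CH2Cl2, −10 °C to rt; aq. potassium sodium tartrate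
Reagents that add atoms: N,O-dimethylhydroxylamine hydrochloride, CNOC.Cl
Why: Weinreb transamidation with an aluminium amide, guided to the exocyclic carbonyl by the aluminium alkoxide of the free β-hydroxyl, should release the auxiliary without touching either stereocentre.

Step 4
Reactants: 9 β-hydroxy Weinreb amide
Product: 10 (2S,3S)-2-(benzyloxymethyl)-3-(4-benzyloxy-3-methoxyphenyl)-N-methoxy-N-methyl-3-(triethylsilyloxy)propanamide
Conditions: Et3SiCl, imidazole, DMF, 0 °C to rt
Reagents that add atoms: chlorotriethylsilane, CC[Si](Cl)(CC)CC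
Why: Silyl ether protection blocks retro-aldol cleavage at the aldehyde stage, and triethylsilyl is chosen because it can later be removed under conditions that leave an alkynyl C–SiMe3 bond intact.

Step 5
Reactants: 10 silylated Weinreb amide
Product: 11 (2S,3S)-2-(benzyloxymethyl)-3-(4-benzyloxy-3-methoxyphenyl)-3-(triethylsilyloxy)propanal
Conditions: i-Bu2AlH, THF, −78 °C; aq. potassium sodium tartrate
Reagents that add atoms: none
Why: Weinreb amide reduction stops at the chelated tetrahedral aluminium adduct, so the aldehyde appears only on the neutral work-up and its α-stereocentre should be kept.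

Step 6
Reactants: 11 α-branched aldehyde
Product: 12 [(1S,2S)-2-(benzyloxymethyl)-1-(4-benzyloxy-3-methoxyphenyl)-4,4-dibromobut-3-enyloxy]triethylsilane
Conditions: CBr4, PPh3, Et3N, CH2Cl2, 0 °C
Reagents that add atoms: carbon tetrabromide, BrC(Br)(Br)Br
Why: The dibromoolefination stage of the Corey–Fuchs reaction is a Wittig-type process without alkoxide base, preferred over a diazophosphonate homologation in K2CO3/MeOH because 11 has an acidic α-hydrogen flanked by two β-oxygen leaving groups.

Step 7
Reactants: 12 1,1-dibromoalkene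
Product: 14 [(1S,2S)-2-(benzyloxymethyl)-1-(4-benzyloxy-3-methoxyphenyl)-4-(trimethylsilyl)but-3-ynyloxy]triethylsilane, via lithium acetylide 13 (not isolated)
Conditions: n-BuLi (2.2 equiv), THF, −78 °C; then Me3SiCl, −78 °C to rt
Reagents that add atoms: chlorotrimethylsilane, C[Si](C)(C)Cl; n-butyllithium, [Li]CCCC (its lithium stands only in 13)
Why: In the second stage of the Corey–Fuchs reaction, bromine–lithium exchange, 1,2-hydrogen shift of the carbenoid and deprotonation give the acetylide, which is C-silylated in the same flask so that no separate capping step is needed.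

Step 8
Reactants: 14 O-triethylsilyl C-trimethylsilyl alkyne
Product: 15 (1S,2S)-2-(benzyloxymethyl)-1-(4-benzyloxy-3-methoxyphenyl)-4-(trimethylsilyl)but-3-yn-1-ol (syn)
Conditions: HF·pyridine, pyridine, THF, 0 °C
Reagents that add atoms: none
Why: Selective O-desilylation should work because buffered HF·pyridine cleaves the Si–O bond of the triethylsilyl ether, the alkynyl C–Si bond needs basic fluoride or alkoxide, and the weakly acidic medium should not ionise the electron-rich benzylic carbinol.

Step 9
Reactants: 16 4-iodo-2-methoxyphenol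
Product: 17 1-(benzyloxy)-4-iodo-2-methoxybenzene
Conditions: BnBr, K2CO3, DMF, rt
Reagents that add atoms: benzyl bromide, BrCc1ccccc1
Why: Williamson ether synthesis on a phenoxide is reliable, and the aryl iodide is inert to these conditions.

Step 10
Reactants: 15 syn homopropargylic alcohol; 17 1-(benzyloxy)-4-iodo-2-methoxybenzene; 18 carbon monoxide
Product: 19 (4-benzyloxy-3-methoxyphenyl)[(2S,3S)-3-(benzyloxymethyl)-2-(4-benzyloxy-3-methoxyphenyl)-5-(trimethylsilyl)-2,3-dihydrofuran-4-yl]methanone (2,3-cis)
Conditions: Pd(PPh3)4 (5 mol %), K2CO3, CO (1 atm), dry MeCN, 50 °C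
Reagents that add atoms: none
Why: Proposed new method: oxidative addition of 17 to zerovalent palladium and insertion of 18 should give an aroylpalladium iodide that binds the alkyne of 15 as a soft π-acid, the hydroxyl (deprotonated by K2CO3 as it attacks) adds anti to C5, and the C4-vinyl(aroyl)palladium species reductively eliminates, so that C(=O)–aryl, O1–C5 and C4–C(=O) are all made in one catalytic cycle. The closest known reaction type is the carbonylative heteroannulation of 2-alkynylphenols with aryl iodides under CO to 3-aroylbenzofurans, and the 5-endo-dig oxypalladation–alkoxycarbonylation of aliphatic 3-yne-1,2-diols shows that an sp3 carbinol can take the place of the phenol; what is new is an aroylpalladium trigger on a non-aromatic homopropargylic alcohol. The oxolane ring closes 5-endo-dig, because attack at the inner alkyne carbon would be a 4-exo closure to a strained oxetane. No stereocentre is made: C2 and C3 are carried over from the aldol, and neither the carbinol C–H nor the propargylic C–H is acidic enough for K2CO3. The step needs oxypalladation to win over aroylation of the hydroxyl, over aryl transfer without CO and over carbonylative coupling at an alkyne C–H; the hindered secondary carbinol sitting next to the bound alkyne, a heterogeneous weak base, the fast CO insertion of an electron-rich arylpalladium at 1 atm and the Me3Si cap are what should secure this, and the equally placed ether oxygen of the CH2OBn arm cannot compete since it has no proton to lose. The silyl group also hinders C5 and polarises the alkyne against attack there, which is why the risk of the route is placed in this step.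

Step 11
Reactants: 19 5-silyl-4-aroyl-2,3-dihydrofuran
Product: 20 (4-benzyloxy-3-methoxyphenyl)[(2S,3S)-3-(benzyloxymethyl)-2-(4-benzyloxy-3-methoxyphenyl)-2,3-dihydrofuran-4-yl]methanone
Conditions: Bu4NF, AcOH, THF, 0 °C to rt
Reagents that add atoms: none
Why: Fluoride-induced protodesilylation of a vinylsilane should be easy here because C5 is bound to O1 and lies β to the aroyl group, whose cis carbonyl oxygen can assist at silicon, while acetic acid supplies the proton and keeps hydroxide away from the vinylogous ester.

Step 12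
Reactants: 20 4-aroyl-2,3-dihydrofuran
Product: 21 (4-benzyloxy-3-methoxyphenyl)[(2S,3S,4S)-3-(benzyloxymethyl)-2-(4-benzyloxy-3-methoxyphenyl)tetrahydrofuran-4-yl]methanone (all-cis)
Conditions: H2 (1–3 atm), 5% Rh/Al2O3, EtOAc, rt
Reagents that add atoms: none
Why: In this heterogeneous syn-hydrogenation the cis C2 aryl and C3 CH2OBn groups keep one ring face off the metal, so both hydrogens should reach C4=C5 from the other face and push the aroyl group to their side (C4 = S), and rhodium on alumina is chosen for its low hydrogenolysis activity toward the benzyl ethers and the benzylic C2–O1 bond.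

Step 13
Reactants: 21 all-cis aryl ketone
Product: 22 (S)-(4-benzyloxy-3-methoxyphenyl)[(2S,3S,4S)-3-(benzyloxymethyl)-2-(4-benzyloxy-3-methoxyphenyl)tetrahydrofuran-4-yl]methanol
Conditions: RuCl(p-cymene)[(S,S)-TsDPEN] (3 mol %), HCO2H–Et3N (5:2), CH2Cl2, 30 °C
Reagents that add atoms: none
Why: In this Noyori asymmetric transfer hydrogenation the (S,S) catalyst recognises the aryl ring by a CH/π contact and should give the S carbinol in the same sense as acetophenone gives (S)-1-phenylethanol, a reagent control that has to override the Felkin-type bias of 21 for the epimer, while the acidic formate medium should not enolise C4.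

Step 14
Reactants: 22 tribenzyl ether
Product: 23 target, (S)-(4-hydroxy-3-methoxyphenyl)[(2S,3S,4S)-2-(4-hydroxy-3-methoxyphenyl)-3-(hydroxymethyl)tetrahydrofuran-4-yl]methanol
Conditions: H2 (1 atm), 10% Pd/C, EtOAc–EtOH, rt, stopped at full conversion
Reagents that add atoms: none
Why: Hydrogenolysis of the three benzyl ethers in a neutral, acid-free solvent should be much faster than cleavage of the secondary benzylic alcohol or the C2–O1 bond, and no stereocentre is involved.

**Compound list**
1 | 3-(benzyloxy)propanoic acid | O=C(O)CCOCc1ccccc1 | starting material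
2 | (S)-4-benzyl-2-oxazolidinone | O=C1N[C@@H](Cc2ccccc2)CO1 | starting material
3 | mixed pivalic anhydride of 1 (not isolated) | CC(C)(C)C(=O)OC(=O)CCOCc1ccccc1 | intermediate
4 | (S)-4-benzyl-3-[3-(benzyloxy)propanoyl]oxazolidin-2-one | O=C(CCOCc1ccccc1)N1[C@@H](Cc2ccccc2)COC1=O | intermediate
5 | O-benzylvanillin | O=Cc1ccc(OCc2ccccc2)c(OC)c1 | starting material
6 | Z-dibutylboron enolate of 4 (not isolated) | CCCCB(CCCC)O/C(=C\COCc1ccccc1)N1[C@@H](Cc2ccccc2)COC1=O | intermediate
7 | dibutylboron aldolate (not isolated) | CCCCB(CCCC)O[C@H](c1ccc(OCc2ccccc2)c(OC)c1)[C@H](COCc1ccccc1)C(=O)N1[C@@H](Cc2ccccc2)COC1=O | intermediate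
8 | (2S,3S) syn-aldol imide | O[C@H](c1ccc(OCc2ccccc2)c(OC)c1)[C@H](COCc1ccccc1)C(=O)N1[C@@H](Cc2ccccc2)COC1=O | intermediate
9 | (2S,3S) β-hydroxy Weinreb amide | O[C@H](c1ccc(OCc2ccccc2)c(OC)c1)[C@H](COCc1ccccc1)C(=O)N(C)OC | intermediate
10 | (2S,3S) triethylsilyl ether of 9 | CC[Si](CC)(CC)O[C@H](c1ccc(OCc2ccccc2)c(OC)c1)[C@H](COCc1ccccc1)C(=O)N(C)OC | intermediate
11 | (2S,3S) aldehyde | CC[Si](CC)(CC)O[C@H](c1ccc(OCc2ccccc2)c(OC)c1)[C@H](COCc1ccccc1)C=O | intermediate
12 | (1S,2S) 1,1-dibromoalkene | CC[Si](CC)(CC)O[C@H](c1ccc(OCc2ccccc2)c(OC)c1)[C@H](COCc1ccccc1)C=C(Br)Br | intermediate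
13 | lithium acetylide (not isolated) | CC[Si](CC)(CC)O[C@H](c1ccc(OCc2ccccc2)c(OC)c1)[C@H](COCc1ccccc1)C#C[Li] | intermediate
14 | (1S,2S) O-triethylsilyl C-trimethylsilyl alkyne | CC[Si](CC)(CC)O[C@H](c1ccc(OCc2ccccc2)c(OC)c1)[C@H](COCc1ccccc1)C#C[Si](C)(C)C | intermediate
15 | (1S,2S)-2-(benzyloxymethyl)-1-(4-benzyloxy-3-methoxyphenyl)-4-(trimethylsilyl)but-3-yn-1-ol | O[C@H](c1ccc(OCc2ccccc2)c(OC)c1)[C@H](COCc1ccccc1)C#C[Si](C)(C)C | intermediate
16 | 4-iodo-2-methoxyphenol | COc1cc(I)ccc1O | starting material
17 | 1-(benzyloxy)-4-iodo-2-methoxybenzene | Ic1ccc(OCc2ccccc2)c(OC)c1 | intermediate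
18 | carbon monoxide | [C-]#[O+] | starting material
19 | (2S,3S) cis-4-aroyl-5-(trimethylsilyl)-2,3-dihydrofuran | O=C(c1ccc(OCc2ccccc2)c(OC)c1)C1=C([Si](C)(C)C)O[C@H](c2ccc(OCc3ccccc3)c(OC)c2)[C@@H]1COCc1ccccc1 | intermediate
20 | (2S,3S) cis-4-aroyl-2,3-dihydrofuran | O=C(c1ccc(OCc2ccccc2)c(OC)c1)C1=CO[C@H](c2ccc(OCc3ccccc3)c(OC)c2)[C@@H]1COCc1ccccc1 | intermediate
21 | (2S,3S,4S) all-cis 4-aroyltetrahydrofuran | O=C(c1ccc(OCc2ccccc2)c(OC)c1)[C@@H]1CO[C@H](c2ccc(OCc3ccccc3)c(OC)c2)[C@@H]1COCc1ccccc1 | intermediate
22 | S carbinol, tribenzyl ether | COc1cc([C@@H](O)[C@@H]2CO[C@H](c3ccc(OCc4ccccc4)c(OC)c3)[C@@H]2COCc2ccccc2)ccc1OCc1ccccc1 | intermediate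
23 | CNP0236765.9 | COc1cc([C@@H](O)[C@@H]2CO[C@H](c3ccc(O)c(OC)c3)[C@@H]2CO)ccc1O | target

**Step count**
Total step count: 14. Longest linear sequence: 13 (steps 1–8 and 10–14).

**Steps most likely to fail**

1. Step 10.
 - Risk: aroylation of the hydroxyl may outrun the hindered 5-endo attack at the silicon-bearing alkyne carbon. Loss of the silyl cap followed by carbonylative coupling at the freed alkyne terminus may do the same.
 - Fallback (sets out from 15, returns at 19): ring closure and acylation are separated into two known reaction types. A 5-endo-dig iodocyclisation of 15 with I2 and NaHCO3 in MeCN at 0 °C should give (2S,3S)-3-(benzyloxymethyl)-2-(4-benzyloxy-3-methoxyphenyl)-4-iodo-5-(trimethylsilyl)-2,3-dihydrofuran F1. A carbonylative Suzuki–Miyaura coupling of F1 with commercial (4-benzyloxy-3-methoxyphenyl)boronic acid (OB(O)c1ccc(OCc2ccccc2)c(OC)c1) then installs the aroyl group and delivers 19. Conditions for the coupling are CO (1 atm), PdCl2(PPh3)2 and K2CO3 in anisole at 80 °C.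

2. Step 13.
 - Risk: turnover may be slow and facial selectivity poor, because the catalyst must deliver hydride against the intrinsic preference of the ketone. Long reaction times also invite epimerisation at C4.
 - Fallback (sets out from 21, returns at 22): substrate control is accepted and the centre is then inverted.
 - Zn(BH4)2 in Et2O at −20 °C should add hydride from the open C5 side, the face favoured by both the Felkin and the O1-chelate arrangement. This gives the R-configured epimeric alcohol F2.
 - A Mitsunobu reaction of F2 with 4-nitrobenzoic acid, PPh3 and diisopropyl azodicarboxylate in THF should give the S-configured 4-nitrobenzoate F3. Any ionisation of the electron-rich benzylic centre is expected to be captured on the same open face and so leads to the same ester.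
 - Methanolysis of F3 with K2CO3 in MeOH gives 22.

3. Step 12.
 - Risk: the push–pull alkene may take up hydrogen sluggishly. Arene saturation, partial loss of benzyl ethers or hydrogenolysis of the C2–O1 bond could then compete.
 - Fallback (sets out from 20, returns at 23): selectivity among the reducible groups is given up and the order of events is changed.
 - Exhaustive hydrogenation of 20 over 10% Pd/C in EtOAc–EtOH under H2 (3 atm) should saturate C4=C5 from the same open face and cleave all three benzyl ethers. The product is the all-cis (4-hydroxy-3-methoxyphenyl)[(2S,3S,4S)-2-(4-hydroxy-3-methoxyphenyl)-3-(hydroxymethyl)tetrahydrofuran-4-yl]methanone F4, whose vanilloyl ketone is too deactivated to be reduced readily.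
 - Transfer hydrogenation of F4 with RuCl(p-cymene)[(S,S)-TsDPEN] and HCO2H–Et3N in EtOAc at rt then sets the carbinol as the last operation and gives 23.

**Further compounds**
F1 | step 10 | (2S,3S)-3-(benzyloxymethyl)-2-(4-benzyloxy-3-methoxyphenyl)-4-iodo-5-(trimethylsilyl)-2,3-dihydrofuran | IC1=C([Si](C)(C)C)O[C@H](c2ccc(OCc3ccccc3)c(OC)c2)[C@@H]1COCc1ccccc1
F2 | step 13 | (R)-(4-benzyloxy-3-methoxyphenyl)[(2S,3S,4S)-3-(benzyloxymethyl)-2-(4-benzyloxy-3-methoxyphenyl)tetrahydrofuran-4-yl]methanol | COc1cc([C@H](O)[C@@H]2CO[C@H](c3ccc(OCc4ccccc4)c(OC)c3)[C@@H]2COCc2ccccc2)ccc1OCc1ccccc1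
F3 | step 13 | (S)-(4-benzyloxy-3-methoxyphenyl)[(2S,3S,4S)-3-(benzyloxymethyl)-2-(4-benzyloxy-3-methoxyphenyl)tetrahydrofuran-4-yl]methyl 4-nitrobenzoate | COc1cc([C@@H](OC(=O)c2ccc(cc2)[N+](=O)[O-])[C@@H]2CO[C@H](c3ccc(OCc4ccccc4)c(OC)c3)[C@@H]2COCc2ccccc2)ccc1OCc1ccccc1
F4 | step 12 | (4-hydroxy-3-methoxyphenyl)[(2S,3S,4S)-2-(4-hydroxy-3-methoxyphenyl)-3-(hydroxymethyl)tetrahydrofuran-4-yl]methanone | O=C(c1ccc(O)c(OC)c1)[C@@H]1CO[C@H](c2ccc(O)c(OC)c2)[C@@H]1CO
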